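Gentiside J is viewed as docosyl salicylate oxygenated once more, so the route rests on disconnecting the C3–O bond of the benzene ring and forming it late by directed C–H oxygenation. The feature exploited is that, with C1 carrying the ester carbon, C3–H is the only hydrogen ortho to the C2 oxygen. A di-tert-butylsilanol attached to that oxygen guides palladium to C3; in one operation the C3–O bond is made and a five-membered 1,3,2-dioxasilole ring (C2–O–Si–O–C3) closes, giving the catechol in bridged, protected form. The precursor is docosyl 2-{[di-tert-butyl(hydroxy)silyl]oxy}benzoate, made in two steps from salicylic acid; buffered fluoride then frees Gentiside J.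

Key step: step 3

Remark: the ring is numbered as in the benzoate (C1 ester carbon, C2 phenol oxygen, C3 the new oxygen). The C3 oxygen of the silicon bridge is assumed to come from an acetate of the oxidant, the original silanol oxygen leaving in acetic acid.

Step 1
Reactants: 1 salicylic acid; 2 1-bromodocosane
Product: 3 docosyl 2-hydroxybenzoate (docosyl salicylate)
Conditions: KHCO3 (1.2 equiv), DMF, 70 °C
Reagents that add atoms: none
Why: Chemoselective SN2 O-alkylation of a carboxylate should work because bicarbonate deprotonates only the carboxylic acid, leaving the internally hydrogen-bonded phenol protonated, so the primary bromide is attacked by the carboxylate alone.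

Step 2
Reactants: 3 docosyl 2-hydroxybenzoate; 4 di-tert-butylsilyl bis(trifluoromethanesulfonate)
Product: 6 docosyl 2-{[di-tert-butyl(hydroxy)silyl]oxy}benzoate, via silyl triflate 5 (not isolated)
Conditions: tBu2Si(OTf)2 (1.2 equiv), 2,6-lutidine (2.5 equiv), CH2Cl2, 0 °C to rt (3 added slowly to the silyl reagent); then sat. aq. NaHCO3, THF, rt
Reagents that add atoms: water, O
Why: O-Silylation of a phenol by a silyl triflate followed by hydrolysis of the remaining Si–OTf bond should stop cleanly at the silanol, since the first triflate is displaced fast, the second is shielded by the two tert-butyl groups and the aryloxy group until water is added, and the same bulk keeps the silanol from condensing to a disiloxane.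

Step 3
Reactants: 6 docosyl 2-{[di-tert-butyl(hydroxy)silyl]oxy}benzoate
Product: 9 docosyl 2,2-di-tert-butyl-2H-1,3,2-benzodioxasilole-4-carboxylate, via C3 acetate 7 (not isolated), via silyl acetate 8 (not isolated)
Conditions: Pd(OPiv)2 (10 mol%), PhI(OAc)2 (2 equiv), toluene, 100 °C
Reagents that add atoms: (diacetoxyiodo)benzene, CC(=O)OI(OC(C)=O)c1ccccc1
Why: Coordination of the Si–OH oxygen to divalent palladium places the metal beside C3–H, which is cleaved by pivalate-assisted concerted metalation–deprotonation to give a six-membered palladacycle (Pd–O–Si–O–C2–C3). Oxidation by PhI(OAc)2 to tetravalent palladium and C–O reductive elimination should then furnish the C3 acetate 7 and return divalent palladium. The acetyl group migrates to the adjacent silanol oxygen to give silyl acetate 8, and the freed C3 phenol attacks silicon in a 5-exo substitution that expels acetic acid, so the five-membered 1,3,2-dioxasilole ring is closed at silicon and not at carbon. The closest known reaction type is the palladium-catalysed silanol-directed ortho C–H oxygenation of phenols to silicon-bridged catechols, here applied to a phenol that carries an ortho ester. No stereocentre is created; the selectivity required is C3 over C4, C5 and C6, and it is secured because the O–Si–O tether on the C2 oxygen reaches only the two ortho positions, of which C1 is fully substituted, while the ester carbonyl is too weak a ligand to steer palladium to C6. The saturated docosyl chain and the ester are expected to be inert to PhI(OAc)2 at 100 °C.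

Step 4
Reactants: 9 docosyl 2,2-di-tert-butyl-2H-1,3,2-benzodioxasilole-4-carboxylate
Product: 10 Gentiside J (docosyl 2,3-dihydroxybenzoate)
Conditions: Bu4NF (2.5 equiv), AcOH (2.5 equiv), THF, 0 °C to rt, argon
Reagents that add atoms: none
Why: Fluoride-mediated cleavage of a cyclic di-tert-butylsilylene should release both aryl oxygens through formation of strong Si–F bonds, while acetic acid protonates the phenoxides at once so that neither air oxidation of a catecholate nor attack on the ester can intervene.

Compound list
1 | salicylic acid (2-hydroxybenzoic acid) | O=C(O)c1ccccc1O | starting material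
2 | 1-bromodocosane | CCCCCCCCCCCCCCCCCCCCCCBr | starting material
3 | docosyl 2-hydroxybenzoate (docosyl salicylate) | CCCCCCCCCCCCCCCCCCCCCCOC(=O)c1ccccc1O | intermediate
4 | di-tert-butylsilyl bis(trifluoromethanesulfonate) | CC(C)(C)[Si](OS(=O)(=O)C(F)(F)F)(OS(=O)(=O)C(F)(F)F)C(C)(C)C | starting material
5 | docosyl 2-{[di-tert-butyl(trifluoromethanesulfonyloxy)silyl]oxy}benzoate | CCCCCCCCCCCCCCCCCCCCCCOC(=O)c1ccccc1O[Si](OS(=O)(=O)C(F)(F)F)(C(C)(C)C)C(C)(C)C | intermediate
6 | docosyl 2-{[di-tert-butyl(hydroxy)silyl]oxy}benzoate | CCCCCCCCCCCCCCCCCCCCCCOC(=O)c1ccccc1O[Si](O)(C(C)(C)C)C(C)(C)C | intermediate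
7 | docosyl 3-acetoxy-2-{[di-tert-butyl(hydroxy)silyl]oxy}benzoate | CCCCCCCCCCCCCCCCCCCCCCOC(=O)c1cccc(OC(C)=O)c1O[Si](O)(C(C)(C)C)C(C)(C)C | intermediate
8 | docosyl 2-{[acetoxy(di-tert-butyl)silyl]oxy}-3-hydroxybenzoate | CCCCCCCCCCCCCCCCCCCCCCOC(=O)c1cccc(O)c1O[Si](OC(C)=O)(C(C)(C)C)C(C)(C)C | intermediate
9 | docosyl 2,2-di-tert-butyl-2H-1,3,2-benzodioxasilole-4-carboxylate | CCCCCCCCCCCCCCCCCCCCCCOC(=O)c1cccc2O[Si](C(C)(C)C)(C(C)(C)C)Oc12 | intermediate
10 | Gentiside J (docosyl 2,3-dihydroxybenzoate) | CCCCCCCCCCCCCCCCCCCCCCOC(=O)c1cccc(O)c1O | target

Total step count: 4
Longest linear sequence: 4 steps (1 → 3 → 6 → 9 → 10)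

Steps most likely to fail

Risk 1, step 3: palladation at C3 may be slow because the silanol tether is crowded by the neighbouring ester and the ring is electron-poor. At 100 °C the tether may then be lost first, by protodesilylation in the acetic acid that builds up or by acyl transfer from the ester to the silanol. The fallback gives up the C–H oxygenation altogether. It sets out from 1-bromodocosane 2, which would alkylate the carboxylate of commercial 2,3-dihydroxybenzoic acid F1 (KHCO3, DMF, 60 °C, argon) by the same chemoselective carboxylate alkylation as in step 1. It comes back to the route directly at Gentiside J 10.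

Risk 2, step 2: a second phenol may displace the remaining triflate on silicon, or the silyl triflate may close onto the neighbouring ester carbonyl with loss of the docosyl group before water is added. The fallback avoids a doubly electrophilic silicon reagent. It sets out from 3, which would be silylated with di-tert-butylchlorosilane (tBu2SiHCl, imidazole, DMF) to docosyl 2-[(di-tert-butylsilyl)oxy]benzoate F2. The Si–H bond would then be brominated (NBS, CH2Cl2, 0 °C) to docosyl 2-{[bromo(di-tert-butyl)silyl]oxy}benzoate F3, and hydrolysis of the Si–Br bond (aq. NaHCO3, THF) comes back to the route at silanol 6.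

Risk 3, step 1: substitution by the waxy, poorly soluble C22 bromide may be slow, and alkylation of the phenol oxygen may creep in on prolonged heating. The fallback changes from carboxylate alkylation to acid-catalysed Fischer esterification. It sets out from salicylic acid 1, which would be heated with 1-docosanol F4 (cat. TsOH·H2O, toluene, reflux, Dean–Stark removal of water), and comes back to the route at ester 3.

Further compounds
F1 | step 3 | 2,3-dihydroxybenzoic acid | O=C(O)c1cccc(O)c1O
F2 | step 2 | docosyl 2-[(di-tert-butylsilyl)oxy]benzoate | CCCCCCCCCCCCCCCCCCCCCCOC(=O)c1ccccc1O[SiH](C(C)(C)C)C(C)(C)C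
F3 | step 2 | docosyl 2-{[bromo(di-tert-butyl)silyl]oxy}benzoate | CCCCCCCCCCCCCCCCCCCCCCOC(=O)c1ccccc1O[Si](Br)(C(C)(C)C)C(C)(C)C
F4 | step 1 | 1-docosanol | CCCCCCCCCCCCCCCCCCCCCCO
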